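## Structural features

The target is a furofuran lignan: a cis-fused 3,7-dioxabicyclo[3.3.0]octane in which two tetrahydrofuran rings share the C8–C8' bond. In lignan numbering ring A is O–C7–C8–C8'–C9' and ring B is O–C7'–C8'–C8–C9. C7 carries a 4-hydroxy-3-methoxyphenyl group (ArA) and C7' a 3-methoxy-4-prenyloxyphenyl group (ArB). The two halves differ only at the phenol oxygen, so the skeleton cannot be made by dimerising one unit. The four stereocentres C7, C8, C8', C7' are contiguous and configured 7R,8S,8'S,7'R: the ring fusion is cis and each aryl group lies on the convex face, cis to the neighbouring bridgehead hydrogen (the relative configuration of pinoresinol). Both benzylic C–O bonds are para to an oxygen donor and ionise under acid, which can epimerise C7 or C7' or lead to Friedel–Crafts closure to an aryltetralin. The aryl prenyl ether tolerates neither Lewis acids nor metathesis catalysts, and the free phenol is sensitive to oxidants. The real difficulty is the absolute configuration of the bridgehead pair C8/C8' in a skeleton whose two aryl groups must arrive separately; the benzylic centres can be set late under substrate control, the bridgeheads cannot. The plan exploits the fact that C7 is bonded to C8 and is 1,3-related to C8' through the ring A oxygen and C9'. C7 can therefore first be attached to both C8 and C8' as the third carbon of a cyclopropane fused to ring B, and the C7–C8' bond can later be exchanged for the C7–O bond of ring A.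

## Logic of the disconnections

21 to 20: the O–Si bond on ArA is cut. The ArA phenol is kept masked to the end so that only one phenol is ever free. The forward step is a buffered fluoride cleavage that must leave the benzylic ethers and the prenyl ether alone.

20 to 18 and 19: the aryl O–CH2 bond of the prenyl ether is cut. The prenyl group would not survive metathesis, Sc(OTf)3 or the acid closure, so it is attached after all of them. This requires the ArB oxygen to be the only free phenol in 18, which an ester/silyl ether pair on the two rings provides.

18 to 16 through 17: the C7–O bond of ring A is cut and C9' is raised to the carboxyl level. Ring A becomes a γ-aryl lactone, the retron of a donor–acceptor cyclopropane. Forward, one hydride reduction must open the lactone and remove the ArB ester, and the acid closure must place ArA on the convex face without disturbing C7'.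

16 to 15: the acyl O–C7 bond is cut and C7 is joined to C8'. The 1,3-related pair C7/C8' becomes one edge of a cyclopropane, ring A disappears, and the three centres C7, C8, C8' reduce to a single question of face. Forward, a Lewis acid must cleave only the C7–C8' bond, the one flanked by donor aryl and acceptor ester, and the ester must give up its alkyl group. For that reason the ester is tert-butyl rather than a simple alkyl ester: it leaves as isobutene and supplies the proton for C8', so no external nucleophile is needed.

15 to 14 and 8: the C7–C8 and C7–C8' bonds are cut. A benzylidene unit is added across the C8=C8' bond of an unsaturated ester; both fragments come from 1. Forward, the ylide must attack the face opposite ArB, and conjugate addition must outrun proton abstraction from 8.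

14 to 13, then to 11 and 12, then to 10, 9 and 1: the C–S bond, the C–Br bond, the benzylic C–H and the O–Si bond are cut in turn. All are routine functional-group steps on an electron-rich benzyl system whose halide and sulfonium salt must be handled cold.

8 to 7: the C8=C8' double bond is cut. Ring B opens to an acyclic diene held together by the C7'–O–C9 ether, and the closure is a five-membered ring-closing metathesis onto a 1,1-disubstituted electron-poor alkene.

7 to 5 and 6: the C7'–O ether bond is cut. This is the only step in which absolute configuration is introduced. Both enantiomers of 5 pass through one allylammonium ion, so no material is lost to resolution. The demand is branched (SN2'–SN2') regiochemistry and the correct sense of induction.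

5 to 4, then to 2 and 3: the C7'–C8' bond is cut. The aldehyde carbon of 2 and the α-carbon of 3 are joined by a Morita–Baylis–Hillman reaction; the racemic carbinol is acceptable because the next step erases it.

2 to 1: the acyl–O bond is cut. The hindered ester protects the ArB phenol and deactivates ArB toward benzylic ionisation.

## Other disconnections considered

Alternative 1: The cut is made at C7–C8 and C7'–C8', leaving C9–C8–C8'–C9' as the chiral butenolide A1, ArA as the dithiane A2 (the dithioacetal of 9) and ArB as the aldehyde A3. In the forward key step lithiated A2 would add to C8 of A1 anti to the acetal alkoxy group, and the lactone enolate would be intercepted at C8' by A3 on the face away from the new substituent, giving A4.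
- In its favour: the whole carbon skeleton and the C8/C8' relationship arise in one three-component step, and each component is one or two steps from 1.
- Against it here: no ring of the target is closed. Dithiane removal, two reductions and a double acid cyclisation follow, all with the prenyl ether of A3 already in place. Reagents that unmask dithianes and the acid of the last step both threaten that group. The auxiliary is stoichiometric and of the less available enantiomeric series.
- Structure: both plans relay configuration to C8/C8' from a five-membered unsaturated carbonyl ring. In A1 the controlling centre is disposable; in the chosen plan it is C7' of the target and is set by catalysis.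
- Mechanism: both begin with conjugate addition anti to a ring substituent. The intermolecular aldol trapping is at least as dependable as the 3-exo-tet closure, but both C7 and C7' would rest on a late cationic closure instead of C7 alone.
- Step economy: the alternative is better, about ten operations against fourteen.

Alternative 2: C8–C8' is cut after C7 and C7' are formally joined, so that the two cinnamate halves sit on a C2-symmetric tether in diester A5. Irradiation of A5, with the tether enantiomer chosen for the required sense of induction, would give the head-to-head all-trans cyclobutane A6, in which the trans-diester maps onto the cis ring fusion and the C7–C7' bond is sacrificial.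
- In its favour: the central bond is made in one step from two inexpensive cinnamate units, and the tether solves the cross-coupling of two different halves. On these points it is the equal or the better of the chosen plan, and its step count would be comparable or lower.
- Against it here: direct excitation of cinnamates tends to end in E/Z isomerisation. Facial control by a flexible ten-membered tether is uncertain. The allyl ether on ArB is a second alkene and still has to become prenyl.
- The most serious objection is the later cleavage of C7–C7'. It needs one-electron oxidation of an electron-rich diarylcyclobutane with capture of both benzylic carbons by the hydroxymethyl groups across the ring, whereas such radical cations normally revert to two alkenes and would take the C8–C8' bond with them.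
- Mechanism: both plans use a sacrificial C–C bond in a strained ring. In 15 that bond is polarised by donor and acceptor and should heterolyse to one cation; in A6 it is a non-polar bond between two similar donors.

Alternative 3: C8–C8' is cut by returning C8 from C8' to the carbon that becomes C7', which expands ring A to the diazo tetrahydropyranone A7. A7 would come from a hetero-Diels–Alder reaction of 9 with a 1-alkoxy-3-silyloxydiene carrying the silyloxymethyl group at its terminus, then conjugate reduction and diazo transfer. Irradiation in methanol would give A8 by Wolff ring contraction.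
- In its favour: C7 and C8 would be set together under catalyst control, which is better than the late cationic closure of the chosen plan. The shift proceeds with retention at C8 and forms ring A outright. C8' is epimerisable and needs no control, which is equal to the chosen plan, where it follows from the ring fusion.
- Against it here: ArB is still missing after A8 and must be added to the ester carbon by an aryl–metal reagent, and ring B is then closed through a C7' cation. The carbene from A7 has the C9' methylene beside it, and a 1,2-hydrogen shift to an enone could compete with contraction. Diene synthesis, reduction and regioselective diazo transfer come before the key step.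
- Structure: ring A is built first and ring B last, the reverse of the chosen plan.
- Step economy: the alternative is the weaker, at an estimated sixteen or more operations.

Key step: step 10

Assumption: in step 4 the quinidine-derived dimer (DHQD)2PHAL is taken to deliver the (S)-ether; should the first run show the opposite sense, the quinine-derived (DHQ)2PHAL replaces it and nothing else changes.

## Route

Step 1
Reactants: 1 vanillin
Product: 2 4-formyl-2-methoxyphenyl 2,2-dimethylpropanoate (O-pivaloylvanillin)
Conditions: PivCl (1.1 equiv), Et3N (1.3 equiv), DMAP (2 mol%), CH2Cl2, 0 °C to rt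
Reagents that add atoms: pivaloyl chloride, CC(C)(C)C(=O)Cl
Why: Acylation of the phenol under nucleophilic catalysis. The hindered ester should survive amines, metathesis, the ylide and Sc(OTf)3, is removed without an extra step by LiAlH4 in step 12, and keeps ArB too electron-poor for C7'–O to ionise later.

Step 2
Reactants: 2 4-formyl-2-methoxyphenyl 2,2-dimethylpropanoate; 3 tert-butyl acrylate
Product: 4 racemic tert-butyl 2-[hydroxy(3-methoxy-4-pivaloyloxyphenyl)methyl]prop-2-enoate
Conditions: DABCO (1.0 equiv), 3 (4 equiv), no solvent, rt, several days
Reagents that add atoms: none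
Why: Morita–Baylis–Hillman reaction; the acyloxy group para to the aldehyde keeps it electrophilic enough for the slow tert-butyl acrylate. The carbinol centre is formed racemic on purpose, since step 4 erases it, and the tert-butyl ester is installed here so that step 11 can shed it as isobutene.

Step 3
Reactants: 4 racemic tert-butyl 2-[hydroxy(3-methoxy-4-pivaloyloxyphenyl)methyl]prop-2-enoate
Product: 5 racemic tert-butyl 2-[(tert-butoxycarbonyloxy)(3-methoxy-4-pivaloyloxyphenyl)methyl]prop-2-enoate
Conditions: Boc2O (1.2 equiv), DMAP (5 mol%), CH2Cl2, 0 °C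
Reagents that add atoms: di-tert-butyl dicarbonate, CC(C)(C)OC(=O)OC(=O)OC(C)(C)C
Why: O-Acylation turns the hydroxyl into a leaving group that releases its own base (tert-butoxide after loss of CO2) in the next step. The reaction is kept cold and short so that the amine catalyst does not transpose the allylic carbonate.

Step 4
Reactants: 5 racemic tert-butyl 2-[(tert-butoxycarbonyloxy)(3-methoxy-4-pivaloyloxyphenyl)methyl]prop-2-enoate; 6 allyl alcohol
Product: 7 tert-butyl 2-[(S)-(3-methoxy-4-pivaloyloxyphenyl)(prop-2-en-1-yloxy)methyl]prop-2-enoate
Conditions: 6 (5 equiv), hydroquinidine 1,4-phthalazinediyl diether, (DHQD)2PHAL (10 mol%), toluene, rt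
Reagents that add atoms: none
Why: Lewis-base-catalysed allylic substitution of a Morita–Baylis–Hillman carbonate: the quinuclidine nitrogen adds SN2' with loss of CO2 and tert-butoxide, which deprotonates 6, and the allyloxide returns SN2' to the benzylic carbon within the chiral pocket of the catalyst. Both enantiomers of 5 pass through the same allylammonium ion, so the step is enantioconvergent and should set C7' as S under catalyst control.

Step 5
Reactants: 7 tert-butyl 2-[(S)-(3-methoxy-4-pivaloyloxyphenyl)(prop-2-en-1-yloxy)methyl]prop-2-enoate
Product: 8 tert-butyl (2S)-2-(3-methoxy-4-pivaloyloxyphenyl)-2,5-dihydrofuran-3-carboxylate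
Conditions: second-generation Grubbs catalyst (H2IMes)(PCy3)Cl2Ru=CHPh (5 mol%), CH2Cl2, 40 °C
Reagents that add atoms: none
Why: Ring-closing metathesis between the allyl ether and the 1,1-disubstituted acrylate alkene forms the C8=C8' bond with loss of ethene. Five-membered closure onto an electron-poor gem-disubstituted alkene is standard with this catalyst, and C7' is not involved.

Step 6
Reactants: 1 vanillin
Product: 9 3-methoxy-4-(triisopropylsilyloxy)benzaldehyde
Conditions: iPr3SiCl (1.1 equiv), imidazole (2 equiv), DMF, rt
Reagents that add atoms: chlorotriisopropylsilane, CC(C)[Si](Cl)(C(C)C)C(C)C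
Why: Silylation of the phenol. The bulky silyl ether should resist amide base, LiAlH4, Sc(OTf)3 and carbonate, and it leaves ArA a strong donor for step 11.

Step 7
Reactants: 9 3-methoxy-4-(triisopropylsilyloxy)benzaldehyde
Product: 10 [3-methoxy-4-(triisopropylsilyloxy)phenyl]methanol
Conditions: NaBH4 (1.0 equiv), MeOH, 0 °C
Reagents that add atoms: none
Why: Borohydride reduction of the aldehyde to the benzylic alcohol.

Step 8
Reactants: 10 [3-methoxy-4-(triisopropylsilyloxy)phenyl]methanol
Product: 11 [4-(bromomethyl)-2-methoxyphenoxy]triisopropylsilane
Conditions: PBr3 (0.4 equiv), Et2O, 0 °C; cold aq. NaHCO3 wash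
Reagents that add atoms: phosphorus tribromide, BrP(Br)Br
Why: Conversion of the benzylic alcohol into the bromide. The electron-rich bromide is labile and is taken on crude.

Step 9
Reactants: 11 [4-(bromomethyl)-2-methoxyphenoxy]triisopropylsilane; 12 dimethyl sulfide
Product: 13 [3-methoxy-4-(triisopropylsilyloxy)benzyl]dimethylsulfonium tetrafluoroborate
Conditions: 12 (5 equiv), NaBF4 (1.2 equiv), MeCN, rt
Reagents that add atoms: sodium tetrafluoroborate, [Na+].F[B-](F)(F)F
Why: S-Alkylation of the sulfide by the benzylic bromide. Exchanging bromide for tetrafluoroborate in the same flask prevents the reverse dealkylation and should give a salt that can be crystallised.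

Step 10
Reactants: 13 [3-methoxy-4-(triisopropylsilyloxy)benzyl]dimethylsulfonium tetrafluoroborate; 8 tert-butyl (2S)-2-(3-methoxy-4-pivaloyloxyphenyl)-2,5-dihydrofuran-3-carboxylate
Product: 15 tert-butyl (1S,2S,5S,6R)-6-[3-methoxy-4-(triisopropylsilyloxy)phenyl]-2-(3-methoxy-4-pivaloyloxyphenyl)-3-oxabicyclo[3.1.0]hexane-1-carboxylate, via sulfonium ylide 14 (not isolated)
Conditions: 13 (1.5 equiv), LiN(SiMe3)2 (1.4 equiv), THF, −78 °C; then 8 (1.0 equiv), −78 to 0 °C
Reagents that add atoms: none
Why: The ylide carbon adds to C8, the β-carbon of the unsaturated ester, and the ester enolate then displaces dimethyl sulfide from C7 in a 3-exo-tet closure, so that C7–C8 and C7–C8' form in one operation (Michael-initiated ring closure). The closest known reaction type is the cyclopropanation of α,β-unsaturated esters with benzylsulfonium ylides (Corey–Chaykovsky type). C8 is set by approach of the ylide to the face of the nearly flat dihydrofuran opposite the C7' aryl group, which projects over the other face. C8' has no freedom, because the three-membered ring can only close cis, on the face that already carries C7. At C7 the aryl group should take the exo position, away from the oxolane ring, but this centre is erased in step 11 and its configuration is of no consequence. The step needs conjugate addition to win over proton abstraction at C9 and over attack on the aryl ester; a preformed ylide with no excess amide base, an electron-rich and therefore more nucleophilic benzylide, and the hindered pivaloate serve this. Loss of the ring oxygen from C7' of the enolate should not compete, because that C–O bond lies close to the nodal plane of the enolate inside the five-membered ring.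

Step 11
Reactants: 15 tert-butyl (1S,2S,5S,6R)-6-[3-methoxy-4-(triisopropylsilyloxy)phenyl]-2-(3-methoxy-4-pivaloyloxyphenyl)-3-oxabicyclo[3.1.0]hexane-1-carboxylate
Product: 16 (1R,4R,5S,8R)-4-[3-methoxy-4-(triisopropylsilyloxy)phenyl]-8-(3-methoxy-4-pivaloyloxyphenyl)-3,7-dioxabicyclo[3.3.0]octan-2-one
Conditions: Sc(OTf)3 (10 mol%), CH2Cl2, 0 °C to rt
Reagents that add atoms: none
Why: Ring expansion of a donor–acceptor cyclopropane: Sc(OTf)3 on the ester carbonyl heterolyses the C7–C8' bond, the only one flanked by aryl donor and ester acceptor, the carbonyl oxygen closes on the benzylic cation, and the tert-butyl group leaves as isobutene with its proton ending on C8'. C8' can only be protonated so that the new lactone is cis-fused to ring B, and ArA should settle on the convex face at C7. The pivaloate keeps ArB too electron-poor for the C7'–O bond to ionise.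

Step 12
Reactants: 16 (1R,4R,5S,8R)-4-[3-methoxy-4-(triisopropylsilyloxy)phenyl]-8-(3-methoxy-4-pivaloyloxyphenyl)-3,7-dioxabicyclo[3.3.0]octan-2-one
Product: 18 2-methoxy-4-[(1R,3aS,4R,6aS)-4-{3-methoxy-4-(triisopropylsilyloxy)phenyl}tetrahydro-1H,3H-furo[3,4-c]furan-1-yl]phenol, via triol 17 (not isolated)
Conditions: LiAlH4 (3 equiv), THF, 0 °C; aq. KNaC4H4O6 work-up; crude 17, camphorsulfonic acid (10 mol%), CH2Cl2–THF, 0 °C
Reagents that add atoms: none
Why: Hydride reduction opens the lactone to the 1,4-diol and cleaves the pivaloate without touching C7', C8 or C8'. Catalytic acid then ionises the ArA-stabilised benzylic alcohol, and the C9' hydroxyl closes ring A with the aryl group on the convex face, the usual course of this SN1 cyclodehydration in furofuran synthesis.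

Step 13
Reactants: 18 2-methoxy-4-[(1R,3aS,4R,6aS)-4-{3-methoxy-4-(triisopropylsilyloxy)phenyl}tetrahydro-1H,3H-furo[3,4-c]furan-1-yl]phenol; 19 prenyl bromide
Product: 20 triisopropyl{2-methoxy-4-[(1R,3aS,4R,6aS)-4-{3-methoxy-4-[(3-methylbut-2-en-1-yl)oxy]phenyl}tetrahydro-1H,3H-furo[3,4-c]furan-1-yl]phenoxy}silane
Conditions: 19 (1.3 equiv), K2CO3 (2 equiv), acetone, 40 °C
Reagents that add atoms: none
Why: Williamson etherification of the only free phenol. The ArA oxygen is still silylated, so the prenyl group can only go to ArB, and no acid or metal catalyst follows that could harm it.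

Step 14
Reactants: 20 triisopropyl{2-methoxy-4-[(1R,3aS,4R,6aS)-4-{3-methoxy-4-[(3-methylbut-2-en-1-yl)oxy]phenyl}tetrahydro-1H,3H-furo[3,4-c]furan-1-yl]phenoxy}silane
Product: 21 2-methoxy-4-[(1R,3aS,4R,6aS)-4-{3-methoxy-4-[(3-methylbut-2-en-1-yl)oxy]phenyl}tetrahydro-1H,3H-furo[3,4-c]furan-1-yl]phenol (target, 7R,7'R,8S,8'S)
Conditions: Bu4NF (1.2 equiv), AcOH (1.2 equiv), THF, 0 °C
Reagents that add atoms: none
Why: Fluoride cleavage of the aryl silyl ether. The acetic acid buffer keeps the liberated phenoxide protonated, so the para benzylic ether is not exposed to base.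

## Compound list

1 | vanillin (4-hydroxy-3-methoxybenzaldehyde) | COc1cc(C=O)ccc1O | starting material
2 | 4-formyl-2-methoxyphenyl 2,2-dimethylpropanoate | COc1cc(C=O)ccc1OC(=O)C(C)(C)C | intermediate
3 | tert-butyl acrylate | C=CC(=O)OC(C)(C)C | starting material
4 | racemic tert-butyl 2-[hydroxy(3-methoxy-4-pivaloyloxyphenyl)methyl]prop-2-enoate | C=C(C(=O)OC(C)(C)C)C(O)c1ccc(OC(=O)C(C)(C)C)c(OC)c1 | intermediate
5 | racemic tert-butyl 2-[(tert-butoxycarbonyloxy)(3-methoxy-4-pivaloyloxyphenyl)methyl]prop-2-enoate | C=C(C(=O)OC(C)(C)C)C(OC(=O)OC(C)(C)C)c1ccc(OC(=O)C(C)(C)C)c(OC)c1 | intermediate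
6 | allyl alcohol (prop-2-en-1-ol) | C=CCO | starting material
7 | tert-butyl 2-[(S)-(3-methoxy-4-pivaloyloxyphenyl)(prop-2-en-1-yloxy)methyl]prop-2-enoate | C=CCO[C@H](C(=C)C(=O)OC(C)(C)C)c1ccc(OC(=O)C(C)(C)C)c(OC)c1 | intermediate
8 | tert-butyl (2S)-2-(3-methoxy-4-pivaloyloxyphenyl)-2,5-dihydrofuran-3-carboxylate | CC(C)(C)OC(=O)C1=CCO[C@H]1c1ccc(OC(=O)C(C)(C)C)c(OC)c1 | intermediate
9 | 3-methoxy-4-(triisopropylsilyloxy)benzaldehyde | COc1cc(C=O)ccc1O[Si](C(C)C)(C(C)C)C(C)C | intermediate
10 | [3-methoxy-4-(triisopropylsilyloxy)phenyl]methanol | COc1cc(CO)ccc1O[Si](C(C)C)(C(C)C)C(C)C | intermediate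
11 | [4-(bromomethyl)-2-methoxyphenoxy]triisopropylsilane | COc1cc(CBr)ccc1O[Si](C(C)C)(C(C)C)C(C)C | intermediate
12 | dimethyl sulfide | CSC | starting material
13 | [3-methoxy-4-(triisopropylsilyloxy)benzyl]dimethylsulfonium tetrafluoroborate | COc1cc(C[S+](C)C)ccc1O[Si](C(C)C)(C(C)C)C(C)C.F[B-](F)(F)F | intermediate
14 | dimethylsulfonium [3-methoxy-4-(triisopropylsilyloxy)phenyl]methylide | COc1cc([CH-][S+](C)C)ccc1O[Si](C(C)C)(C(C)C)C(C)C | intermediate
15 | tert-butyl (1S,2S,5S,6R)-6-[3-methoxy-4-(triisopropylsilyloxy)phenyl]-2-(3-methoxy-4-pivaloyloxyphenyl)-3-oxabicyclo[3.1.0]hexane-1-carboxylate (cyclopropane trans to the C2 aryl group, C6 aryl exo) | CC(C)(C)OC(=O)[C@@]12[C@@H](c3ccc(O[Si](C(C)C)(C(C)C)C(C)C)c(OC)c3)[C@@H]1CO[C@H]2c1ccc(OC(=O)C(C)(C)C)c(OC)c1 | intermediate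
16 | (1R,4R,5S,8R)-4-[3-methoxy-4-(triisopropylsilyloxy)phenyl]-8-(3-methoxy-4-pivaloyloxyphenyl)-3,7-dioxabicyclo[3.3.0]octan-2-one (cis-fused, both aryl groups exo) | COc1cc([C@@H]2OC(=O)[C@@H]3[C@H]2CO[C@H]3c2ccc(OC(=O)C(C)(C)C)c(OC)c2)ccc1O[Si](C(C)C)(C(C)C)C(C)C | intermediate
17 | 4-[(2R,3S,4S)-4-{(R)-hydroxy[3-methoxy-4-(triisopropylsilyloxy)phenyl]methyl}-3-(hydroxymethyl)oxolan-2-yl]-2-methoxyphenol | COc1cc([C@H](O)[C@@H]2CO[C@@H](c3ccc(O)c(OC)c3)[C@@H]2CO)ccc1O[Si](C(C)C)(C(C)C)C(C)C | intermediate
18 | 2-methoxy-4-[(1R,3aS,4R,6aS)-4-{3-methoxy-4-(triisopropylsilyloxy)phenyl}tetrahydro-1H,3H-furo[3,4-c]furan-1-yl]phenol | COc1cc([C@@H]2OC[C@@H]3[C@H]2CO[C@H]3c2ccc(O)c(OC)c2)ccc1O[Si](C(C)C)(C(C)C)C(C)C | intermediate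
19 | prenyl bromide (1-bromo-3-methylbut-2-ene) | CC(C)=CCBr | starting material
20 | triisopropyl{2-methoxy-4-[(1R,3aS,4R,6aS)-4-{3-methoxy-4-[(3-methylbut-2-en-1-yl)oxy]phenyl}tetrahydro-1H,3H-furo[3,4-c]furan-1-yl]phenoxy}silane | COc1cc([C@@H]2OC[C@@H]3[C@H]2CO[C@H]3c2ccc(OCC=C(C)C)c(OC)c2)ccc1O[Si](C(C)C)(C(C)C)C(C)C | intermediate
21 | 2-methoxy-4-[(1R,3aS,4R,6aS)-4-{3-methoxy-4-[(3-methylbut-2-en-1-yl)oxy]phenyl}tetrahydro-1H,3H-furo[3,4-c]furan-1-yl]phenol | COc1cc([C@@H]2OC[C@@H]3[C@H]2CO[C@H]3c2ccc(OCC=C(C)C)c(OC)c2)ccc1O | target

## Step count and least certain steps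

Total: 14 steps. Longest linear sequence: 10 steps (steps 1–5, then 10–14); the ArA branch (steps 6–9) joins at step 10.

Step 10 (key step). The conjugate addition to a trisubstituted, α-branched enoate may be slow. The ylide would then be consumed by Sommelet–Hauser rearrangement through its S-methylide, or would act as a base at C9 of 8 and move the double bond out of conjugation. Facial discrimination may also be incomplete, because the directing aryl group is 1,3 to the carbon attacked. The fallback sets out from 9 and 8 and returns at 15. Compound 9 is condensed with tosylhydrazide to the tosylhydrazone F1. Its sodium salt (NaOMe) is warmed at 40–50 °C with a phase-transfer salt in the presence of 8 (Bamford–Stevens conditions), releasing the aryldiazomethane F2. F2 adds as a 1,3-dipole, carbon to C8 and nitrogen to C8', on the face away from ArB, to give the 1-pyrazoline F3. Here the bond next to the directing aryl group forms in the same concerted event, so the facial bias should be stronger. Gentle heating or irradiation at 350 nm expels N2 from F3 and closes the C7–C8' bond.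

Step 11. Ionisation without ring closure is the main danger: loss of the C8 proton to a styrene, Friedel–Crafts attack of C7 on ArB, or loss of the silyl group. A single ester is also a weaker acceptor than the usual malonate, so the cyclopropane may resist opening. The fallback sets out from 15 and returns at 16, changing the substrate and the mode of activation. Trifluoroacetic acid in CH2Cl2 at 0 °C removes the tert-butyl group to give the carboxylic acid F4. F4 is then isomerised in hexafluoroisopropanol with catalytic TfOH, the carboxyl group serving as internal nucleophile and as proton source for C8'. This is the known acid-mediated lactonisation of 2-arylcyclopropanecarboxylic acids.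

Step 4. The enantioselectivity may be low, or of the opposite sense, with an aliphatic alcohol as nucleophile and a bulky tert-butyl ester; direct substitution without transposition may also erode regiochemistry. The fallback sets out from 5 and 6 and returns at 8. DABCO in place of the chiral amine gives the racemic ether F5, and the metathesis of step 5 gives the racemic dihydrofuran F6. F6 is resolved by preparative chromatography on a polysaccharide carbamate chiral stationary phase, and the (R)-enantiomer F7 is set aside.

Step 12. Prolonged contact with acid could ionise the C7'–O bond of ring B, now para to a free phenol, and epimerise C7'. The C7 cation could attack ArB instead of the hydroxyl, and the facial preference at C7 may be incomplete. The fallback sets out from 17, isolated after the hydride work-up, and returns at 20, avoiding acid altogether. The phenol of 17 is alkylated with 19 (K2CO3, acetone) to the diol prenyl ether F8. MsCl (1.05 equiv) and Et3N in CH2Cl2 at −20 °C to rt sulfonylate the primary C9' hydroxyl to the mesylate F9, which the C7 hydroxyl displaces in a 5-exo-tet closure. C7 keeps the configuration it already has from 16.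

Step 2. Conversion with the hindered acrylate is slow, and over long reaction times the amine and traces of water may strip the activated aryl ester of 2. The fallback sets out from 2 and returns at 4. Hydroalumination of tert-butyl propiolate with iBu2AlH and N-methylmorpholine N-oxide in THF at 0 °C gives the α-aluminoacrylate F10. F10 adds to the aldehyde of 2 within hours (vinylalumination), and aqueous work-up releases 4.

## Further compounds

F1 | step 10 | N'-{(E)-[3-methoxy-4-(triisopropylsilyloxy)phenyl]methylidene}-4-methylbenzenesulfonohydrazide | COc1cc(/C=N/NS(=O)(=O)c2ccc(C)cc2)ccc1O[Si](C(C)C)(C(C)C)C(C)C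
F2 | step 10 | [4-(diazomethyl)-2-methoxyphenoxy]triisopropylsilane | COc1cc(C=[N+]=[N-])ccc1O[Si](C(C)C)(C(C)C)C(C)C
F3 | step 10 | tert-butyl 4-[3-methoxy-4-(triisopropylsilyloxy)phenyl]-8-(3-methoxy-4-pivaloyloxyphenyl)-7-oxa-2,3-diazabicyclo[3.3.0]oct-2-ene-1-carboxylate (diazene bridge trans to the C8 aryl group, C4 aryl exo) | CC(C)(C)OC(=O)[C@@]12N=N[C@@H](c3ccc(O[Si](C(C)C)(C(C)C)C(C)C)c(OC)c3)[C@@H]1CO[C@H]2c1ccc(OC(=O)C(C)(C)C)c(OC)c1
F4 | step 11 | (1S,2S,5S,6R)-6-[3-methoxy-4-(triisopropylsilyloxy)phenyl]-2-(3-methoxy-4-pivaloyloxyphenyl)-3-oxabicyclo[3.1.0]hexane-1-carboxylic acid | OC(=O)[C@@]12[C@@H](c3ccc(O[Si](C(C)C)(C(C)C)C(C)C)c(OC)c3)[C@@H]1CO[C@H]2c1ccc(OC(=O)C(C)(C)C)c(OC)c1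
F5 | step 4 | racemic tert-butyl 2-[(3-methoxy-4-pivaloyloxyphenyl)(prop-2-en-1-yloxy)methyl]prop-2-enoate | C=CCOC(C(=C)C(=O)OC(C)(C)C)c1ccc(OC(=O)C(C)(C)C)c(OC)c1
F6 | step 4 | racemic tert-butyl 2-(3-methoxy-4-pivaloyloxyphenyl)-2,5-dihydrofuran-3-carboxylate | CC(C)(C)OC(=O)C1=CCOC1c1ccc(OC(=O)C(C)(C)C)c(OC)c1
F7 | step 4 | tert-butyl (2R)-2-(3-methoxy-4-pivaloyloxyphenyl)-2,5-dihydrofuran-3-carboxylate | CC(C)(C)OC(=O)C1=CCO[C@@H]1c1ccc(OC(=O)C(C)(C)C)c(OC)c1
F8 | step 12 | (R)-[(3S,4S,5R)-4-(hydroxymethyl)-5-{3-methoxy-4-[(3-methylbut-2-en-1-yl)oxy]phenyl}oxolan-3-yl][3-methoxy-4-(triisopropylsilyloxy)phenyl]methanol | COc1cc([C@H](O)[C@@H]2CO[C@@H](c3ccc(OCC=C(C)C)c(OC)c3)[C@@H]2CO)ccc1O[Si](C(C)C)(C(C)C)C(C)C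
F9 | step 12 | [(2R,3S,4S)-4-{(R)-hydroxy[3-methoxy-4-(triisopropylsilyloxy)phenyl]methyl}-2-{3-methoxy-4-[(3-methylbut-2-en-1-yl)oxy]phenyl}oxolan-3-yl]methyl methanesulfonate | COc1cc([C@H](O)[C@@H]2CO[C@@H](c3ccc(OCC=C(C)C)c(OC)c3)[C@@H]2COS(C)(=O)=O)ccc1O[Si](C(C)C)(C(C)C)C(C)C
F10 | step 2 | [1-(tert-butoxycarbonyl)ethenyl]bis(2-methylpropyl)aluminium | CC(C)C[Al](CC(C)C)C(=C)C(=O)OC(C)(C)C
A1 | alternative 1 | (5S)-5-{[(1S,2R,5S)-5-methyl-2-(propan-2-yl)cyclohexyl]oxy}furan-2(5H)-one | O=C1C=C[C@@H](O[C@H]2C[C@@H](C)CC[C@@H]2C(C)C)O1
A2 | alternative 1 | 2-[3-methoxy-4-(triisopropylsilyloxy)phenyl]-1,3-dithiane | COc1cc(C2SCCCS2)ccc1O[Si](C(C)C)(C(C)C)C(C)C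
A3 | alternative 1 | 3-methoxy-4-[(3-methylbut-2-en-1-yl)oxy]benzaldehyde | COc1cc(C=O)ccc1OCC=C(C)C
A4 | alternative 1 | 3,4-trans-4,5-trans-3-[hydroxy{3-methoxy-4-[(3-methylbut-2-en-1-yl)oxy]phenyl}methyl]-4-{2-[3-methoxy-4-(triisopropylsilyloxy)phenyl]-1,3-dithian-2-yl}-5-{[(1S,2R,5S)-5-methyl-2-(propan-2-yl)cyclohexyl]oxy}dihydrofuran-2(3H)-one (carbinol centre drawn arbitrarily) | O=C1[C@@H]([C@@H](O)c2ccc(OCC=C(C)C)c(OC)c2)[C@H](C2(SCCCS2)c2ccc(O[Si](C(C)C)(C(C)C)C(C)C)c(OC)c2)[C@@H](O[C@H]2C[C@@H](C)CC[C@@H]2C(C)C)O1
A5 | alternative 2 | (trans-2,2-dimethyl-1,3-dioxolane-4,5-diyl)dimethyl mixed diester of (E)-3-[3-methoxy-4-(triisopropylsilyloxy)phenyl]prop-2-enoic acid and (E)-3-[3-methoxy-4-(prop-2-en-1-yloxy)phenyl]prop-2-enoic acid (one enantiomer; the structures of A5 and A6 do not show the hand of the tether) | C=CCOc1ccc(/C=C/C(=O)OCC2OC(C)(C)OC2COC(=O)/C=C/c2ccc(O[Si](C(C)C)(C(C)C)C(C)C)c(OC)c2)cc1OC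
A6 | alternative 2 | cyclic (trans-2,2-dimethyl-1,3-dioxolane-4,5-diyl)dimethyl diester of all-trans-3-[3-methoxy-4-(triisopropylsilyloxy)phenyl]-4-[3-methoxy-4-(prop-2-en-1-yloxy)phenyl]cyclobutane-1,2-dicarboxylic acid | COc1cc(ccc1O[Si](C(C)C)(C(C)C)C(C)C)[C@@H]1[C@@H](c4ccc(OCC=C)c(OC)c4)[C@@H]2C(=O)OCC3OC(C)(C)OC3COC(=O)[C@@H]12
A7 | alternative 3 | 2,3-trans-3-[(tert-butyldimethylsilyloxy)methyl]-5-diazo-2-[3-methoxy-4-(triisopropylsilyloxy)phenyl]oxan-4-one | COc1cc(ccc1O[Si](C(C)C)(C(C)C)C(C)C)[C@@H]1OCC(=[N+]=[N-])C(=O)[C@H]1CO[Si](C)(C)C(C)(C)C
A8 | alternative 3 | methyl 4-[(tert-butyldimethylsilyloxy)methyl]-5-[3-methoxy-4-(triisopropylsilyloxy)phenyl]oxolane-3-carboxylate (4,5-trans, 3,4-cis drawn) | COc1cc(ccc1O[Si](C(C)C)(C(C)C)C(C)C)[C@@H]1OC[C@@H](C(=O)OC)[C@H]1CO[Si](C)(C)C(C)(C)C
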